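At early times the grey flask ran fast: by 1.50 h it had consumed 56.3% of its electrophile, but the next 6.50 h added just 16 percentage points.

| flask | electrophile | nucleophile | remark | time |
|---|---|---|---|---|
| grey | 0.13 M | 0.15 M | run made earlier |  |
| theta | 0.13 M | 0.140 M |  | 12 h |
| alpha | 0.13 M | 0.180 M |  | 12 h |

- grey (time / h: electrophile / %, product / %): 1.50: 43.7, 59.4; 3.00: 37.4, 60.2; 5.00: 32.4, 67.1; 6.00: 31.1, 68.0; 8.00: 27.9, 73.2

(scatter of a reading: 1 percentage point)

- the earlier runs were read with a standard deviation of 1 percentage point
- steps thought possible: acid set free -> by-product carried off; nucleophile + acid set free <-> protonated nucleophile; electrophile + nucleophile -> acid set free + product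

So I asked what could brake a flask there. If each acid set free protonates a second nucleophile, nucleophile goes two per electrophile and is the limiting reagent. For grey that gives 57.7%, and this two-for-one limit L is half the nucleophile charged divided by the electrophile charged. But grey read 72.1% reacted at 8.00 h, which is 14 points beyond L against a scatter of 1 point, so a slow second stage lay on top of the limit.

* part of the electrophile that has reacted at the end, theta
* part of the electrophile that has reacted at the end, alpha
* what raising the concentration of nucleophile from its lowest to its highest value here does to the part of the electrophile that has reacted (changes below 5 percentage points count as none) (no change / it falls / it rises)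

My first round for 12 h was therefore L itself: 53.8% for theta, 69.2% for alpha. Then I went round once more and added the slow stage. From 5.00 h to 8.00 h grey's electrophile fell 4.5 points; at that pace it would lose 6 points more by 12 h, putting grey 20 points above L. Adding that same gain, I committed to 74.3% for theta and 89.6% for alpha, a difference of 15 points.

The forecast, reasoning that “each acid released protonates a second nucleophile”, gave 74% (70% to 78%) for theta and 86% (80% to 92%) for alpha, with the trend it rises; its alpha stood lower than mine.

Theta reached 77.8% and alpha 89.7%, a change of 12 points: it rises.

    acid set free → by-product carried off (k = 5.70 h⁻¹)
    nucleophile + acid set free ⇌ protonated nucleophile, settled at all times (K = 13000 L mol⁻¹)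
    electrophile + nucleophile → acid set free + product (k = 19.0 L mol⁻¹ h⁻¹)

At 12.0 h alpha still held 3.71% of its charged nucleophile free. Against L, the gain was 24 points in theta and 20 points in alpha. A neighbouring flask, alpha's charge but with 0.045 M of nucleophile, has L of 17.3%; it reached 33.1% at 12.0 h, which is 16 points above its L.

Readings and results are calculated with constants of no real substance; noise was put on by code.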